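Read the run below as two chemists read it, and carry one number away from it.

- elm: starting material 0.050 M; second substrate 0.0475 M; capture agent 1 mM; enzyme 25 µM; the very flask that is asked about, followed so far
- flask: starting material 0.050 M; second substrate 0.0475 M; capture agent 1.00 mM; enzyme 25 µM; time 8.0 d
elm run (percent of the starting material charged): time / d: target / % = 0.500: 20.6; 0.833: 19.0; 1.25: 16.1; 1.67: 13.7; 3.00: 10.4; 4.00: 10.9; 6.00: 9.9

(each reading ± 0.5 percentage points)
- Friday's: at 8.0 d add enzyme, 100% of the amount charged, then wait 2.5 d
- Saturday's: change nothing and wait 2.5 d more
- Tuesday's: at 8.0 d add second substrate, 50.0% of the amount charged, then wait 2.5 d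
- Wednesday's: at 8.0 d take out 90% of the target then present, then wait 2.5 d
- target taken out counts as made
- the numbers in the tables scatter with a standard deviation of 0.5 percentage points
- additions bring no volume worth counting
1. target, in percent of the starting material first charged, at 8.0 d
2. what to do for the largest gain in target; "none" if nothing gains more than 2 percentage points (Friday's / Saturday's / Tuesday's / Wednesday's / none)
3. target present, with what was taken out counted in, in percent of the starting material first charged, after Saturday's
4. target present, with what was taken out counted in, in percent of the starting material first charged, after Wednesday's

Both chemists see target at a highest reading of 20.6% at 0.500 d, then falling and flat from 3.00 d on. The last three readings average 10.4%.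

The first chemist calls this flat stretch an equilibrium between the reactants and target. Waiting then gains nothing, and target taken out re-forms.

The second chemist objects that one reversible step climbs to its plateau without overshooting, so target must be passing into a partner form. The flat stretch then means that the feed has stopped, with the enzyme no longer working. This view gives a simple measure, N, the number of target molecules left standing per enzyme charged: 208, from 10.4% of the starting material and the enzyme charge.

A fresh equal charge of enzyme should then add 10 percentage points. For Wednesday's, the second chemist takes the symmetric case as the zero of the scale. The plateau is about half of the highest reading, so the pool splits roughly evenly. Taking out 9.36% and letting the remainder split again gains 4.6 points, which is less than Friday's. The second chemist therefore chooses Friday's.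

The forecast is the first chemist's: 10.2% now (9.6% to 10.8%), 10.2% after Saturday's (9.5% to 10.9%), 16.5% after Wednesday's (11% to 18.5%), and Wednesday's as the choice, since “more enzyme doesn't move an equilibrium”.

The simulation gives 9.98% now, 9.96% after Saturday's and 14.6% after Wednesday's. The best choice is Friday's, gaining 9.3 points, more than the 4.6 points for Wednesday's and the −0.029 points for Tuesday's. The second chemist wins the choice. The first chemist's picture of a finished reaction comes closer in a neighbour flask with second substrate at 0.19 M, where 0.840% of the starting material is left at 8.00 d, less than the 75.1% left in this flask.

    starting material + enzyme ⇌ starting complex (K = 15.0 M⁻¹, k = 3900 M⁻¹ min⁻¹)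
    second substrate + starting complex ⇌ ternary complex (K = 8.20 M⁻¹, k = 2000 M⁻¹ min⁻¹)
    ternary complex → enzyme + target (k = 41.0 min⁻¹)
    target ⇌ isomer of the product (K = 1.50, k = 3.20 × 10⁻⁴ min⁻¹)
    capture agent + starting complex → trapped intermediate (k = 24.0 M⁻¹ min⁻¹)

In this flask, half of the turnover of the step from starting material and enzyme was done by 0.0514 d, far sooner than the asked time of 8.0 d. By 0.800 d the catalyst stood >99.9% as trapped intermediate, with 75.1% of the starting material still unbound. Against the 10 points that N gave for Friday's, the flask gains 9.3 points. In a neighbour flask with 6.2 × 10⁻⁶ M enzyme, N gives 2.58%, and that flask holds 2.74% target.

(The readings are simulated with constants of no real substance; scatter was added.)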